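The bonds C4a–C8a and C7–C8 are cut together. One rhodium-catalysed intramolecular [4+2] cycloaddition joins an N-ethynyl carbamate (C8a≡C8 on N1) to a 2-alkyl-1,3-diene (C4a=C5–C6=C7) held on the N1–C2–C3–C4 tether. It closes the piperidine ring and the carbocycle at once and sets C4a from the alanine-derived C2 centre. The step exploits that N1 sits directly on C8a and that the carbocycle carries its only substituent at C5. The precursor is an acyclic ynamide–diene. The two ring alkenes left behind (C8a=C8, C5=C6) are then hydrogenated from one face to fix C8a and C5.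

Key step: step 11

Assumption: atom numbers are those of the decahydroquinoline (N1, C2–C8a; side chain C1'–C8'); (R)-1,2-epoxypentane and N-Boc-L-alaninal are bought as single enantiomers, the aldehyde being used at once because it epimerises on storage.

Step 1
Reactants: 1 (R)-1,2-epoxypentane; 2 6-bromohex-1-ene
Product: 4 (R)-undec-10-en-4-ol, via hex-5-en-1-ylmagnesium bromide 3 (not isolated)
Conditions: 2, Mg, THF, rt; then 1, CuI (10 mol %), THF, −30 → 0 °C; aq. NH4Cl
Reagents that add atoms: magnesium, [Mg] (carried only in intermediate 3)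
Why: Copper-catalysed SN2 opening of a terminal epoxide by a primary Grignard reagent occurs at the CH2 carbon, so the stereocentre of 1 is untouched and becomes C5' (R).

Step 2
Reactants: 4 (R)-undec-10-en-4-ol
Product: 5 (R)-8-tert-butoxyundec-1-ene
Conditions: tert-butyl 2,2,2-trichloroacetimidate (2 equiv), BF3·OEt2 (cat.), cyclohexane/CH2Cl2, rt
Reagents that add atoms: tert-butyl 2,2,2-trichloroacetimidate, CC(C)(C)OC(=N)C(Cl)(Cl)Cl
Why: Acid-catalysed trichloroacetimidate etherification should give a tert-butyl ether that resists base, fluoride, metathesis and hydrogenation and leaves with the Boc group in the last step.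

Step 3
Reactants: 5 (R)-8-tert-butoxyundec-1-ene
Product: 7 (R)-7-tert-butoxydecanal, via secondary ozonide 6 (not isolated)
Conditions: O3, CH2Cl2, −78 °C; then PPh3, −78 °C → rt
Reagents that add atoms: ozone, [O-][O+]=O
Why: Ozonolysis with reductive work-up cleaves only the terminal alkene and gives the aldehyde one carbon shorter, the ether being inert.

Step 4
Reactants: 7 (R)-7-tert-butoxydecanal
Product: 8 (R)-7-tert-butoxy-2-methylidenedecanal
Conditions: 37% aq. CH2O, pyrrolidine (10 mol %), propionic acid (10 mol %), i-PrOH, 45 °C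
Reagents that add atoms: formaldehyde, C=O
Why: Amine/acid-catalysed Mannich condensation and β-elimination (organocatalytic α-methylenation of an aldehyde) should give the 2-alkylacrolein needed as metathesis partner; its α-carbon becomes C5 and its CHO carbon C6.

Step 5
Reactants: 9 N-Boc-L-alaninal [tert-butyl N-[(2S)-1-oxopropan-2-yl]carbamate]
Product: 10 tert-butyl N-[(2S,3R)-3-hydroxyhex-5-en-2-yl]carbamate
Conditions: (+)-Ipc2BOMe, allylMgBr, Et2O, 0 °C → rt; then 9, −78 °C; NaOH, H2O2, rt
Reagents that add atoms: (+)-B-allyldiisopinocampheylborane (made in the flask from (+)-B-methoxydiisopinocampheylborane and allylmagnesium bromide), C=CCB([C@H]1C[C@H]2C[C@@H]([C@@H]1C)C2(C)C)[C@H]1C[C@H]2C[C@@H]([C@@H]1C)C2(C)C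
Why: Brown allylboration through a closed chair transition state; the reagent derived from (−)-α-pinene should attack the re face of the aldehyde and set C3 as R (anti to the C2–N bond) under reagent control.

Step 6
Reactants: 10 tert-butyl N-[(2S,3R)-3-hydroxyhex-5-en-2-yl]carbamate
Product: 11 tert-butyl N-[(2S,3R)-3-[(tert-butyldimethylsilyl)oxy]hex-5-en-2-yl]carbamate
Conditions: TBSCl, imidazole, DMF, rt
Reagents that add atoms: tert-butylchlorodimethylsilane, CC(C)(C)[Si](C)(C)Cl
Why: Imidazole-promoted silylation protects the secondary alcohol while the carbamate N–H stays free for the later N-alkynylation.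

Step 7
Reactants: 11 tert-butyl N-[(2S,3R)-3-[(tert-butyldimethylsilyl)oxy]hex-5-en-2-yl]carbamate; 8 (R)-7-tert-butoxy-2-methylidenedecanal
Product: 12 tert-butyl N-[(2S,3R,5E,11R)-11-tert-butoxy-3-[(tert-butyldimethylsilyl)oxy]-6-formyltetradec-5-en-2-yl]carbamate
Conditions: 8 (2 equiv), second-generation Hoveyda–Grubbs catalyst [RuCl2(H2IMes)(=CH-C6H4-2-OiPr)] (5 mol %), CH2Cl2, 40 °C
Reagents that add atoms: none
Why: Olefin cross-metathesis of a terminal alkene with an electron-poor 2-alkylacrolein (which does not homodimerise) should give the cross product as the (E)-2-alkyl-2-enal under thermodynamic control.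

Step 8
Reactants: 12 tert-butyl N-[(2S,3R,5E,11R)-11-tert-butoxy-3-[(tert-butyldimethylsilyl)oxy]-6-formyltetradec-5-en-2-yl]carbamate
Product: 13 tert-butyl N-[(2S,3R,5E,11R)-11-tert-butoxy-3-[(tert-butyldimethylsilyl)oxy]-6-ethenyltetradec-5-en-2-yl]carbamate
Conditions: Ph3PCH3Br, KHMDS (excess ylide), THF, 0 °C; then 12, −78 → 0 °C
Reagents that add atoms: methylenetriphenylphosphorane (made in the flask from methyltriphenylphosphonium bromide and KHMDS), C=P(c1ccccc1)(c1ccccc1)c1ccccc1
Why: Wittig methylenation of the enal is fast at low temperature and keeps the E geometry, so the tether carbon C4 ends up trans to the new vinyl group (C6=C7).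

Step 9
Reactants: 13 tert-butyl N-[(2S,3R,5E,11R)-11-tert-butoxy-3-[(tert-butyldimethylsilyl)oxy]-6-ethenyltetradec-5-en-2-yl]carbamate
Product: 14 tert-butyl N-[(2S,3R,5E,11R)-11-tert-butoxy-3-[(tert-butyldimethylsilyl)oxy]-6-ethenyltetradec-5-en-2-yl]-N-[2-(triisopropylsilyl)ethynyl]carbamate
Conditions: KHMDS (1.0 equiv), CuI (1.0 equiv), pyridine/THF, 0 °C → rt; (bromoethynyl)triisopropylsilane (2 equiv, slow addition), rt
Reagents that add atoms: (bromoethynyl)triisopropylsilane, CC(C)[Si](C#CBr)(C(C)C)C(C)C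
Why: Copper-mediated N-alkynylation of the pre-formed copper carbamate with a 1-bromoalkyne (Ullmann-type C(sp)–N coupling) should give the silyl-capped ynamide at room temperature, where alkyne homocoupling is slow.

Step 10
Reactants: 14 tert-butyl N-[(2S,3R,5E,11R)-11-tert-butoxy-3-[(tert-butyldimethylsilyl)oxy]-6-ethenyltetradec-5-en-2-yl]-N-[2-(triisopropylsilyl)ethynyl]carbamate
Product: 15 tert-butyl N-[(2S,3R,5E,11R)-11-tert-butoxy-3-[(tert-butyldimethylsilyl)oxy]-6-ethenyltetradec-5-en-2-yl]-N-ethynylcarbamate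
Conditions: TBAF (1.1 equiv), THF, −20 → 0 °C, 15 min
Reagents that add atoms: none
Why: Fluoride-induced protodesilylation of the polarised ynamide C(sp)–Si bond should be much faster than cleavage of the hindered secondary TBS ether.

Step 11
Reactants: 15 tert-butyl N-[(2S,3R,5E,11R)-11-tert-butoxy-3-[(tert-butyldimethylsilyl)oxy]-6-ethenyltetradec-5-en-2-yl]-N-ethynylcarbamate
Product: 16 tert-butyl (2S,3R,4aS)-5-[(5R)-5-tert-butoxyoctyl]-3-[(tert-butyldimethylsilyl)oxy]-2-methyl-3,4,4a,7-tetrahydroquinoline-1(2H)-carboxylate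
Conditions: [RhCl(cod)]2 (5 mol %), P[OCH(CF3)2]3 (20 mol %), THF, 50 °C
Reagents that add atoms: none
Why: Monovalent rhodium binds the ynamide and the s-cis diene of 15, oxidative cyclisation joins C4a to C8a (a rhodacycle with an η3-allyl unit over C5–C7) and reductive elimination then joins C7 to C8, so the N-heterocycle and the cyclohexa-1,4-diene arise in one operation. The closest known reaction type is the rhodium-catalysed intramolecular [4+2] cycloaddition of tethered diene–ynes (a metal-mediated intramolecular Diels–Alder reaction), and ynamides are established 2π partners in rhodium-catalysed cycloadditions. The nitrogen ring closes in the 6-exo-dig mode (C4a onto C8a, C8 left outside that ring) and the carbocycle closes as the six-membered ring of the [4+2] union of C4a=C5–C6=C7 with C8a≡C8. The only new stereocentre, C4a, is controlled by C2: A(1,3) strain between the planar N-Boc group and the C2 methyl group forces that methyl (and the trans C3–OTBS group) pseudoaxial in the half-chair tether, the diene must sit pseudoequatorial at C4a to reach C8, and H4a therefore ends up anti to the C2 methyl group (4aS). The step needs diastereofacial selectivity at C4a and cycloaddition in preference to alkyne oligomerisation; the first is secured by the C2/N-Boc pair, the second by the short disubstituted tether, the unsubstituted termini C7 and C8 and the E geometry that places the tether on the outside of the diene. C8a and C5 stay trigonal on purpose, so no cis/trans ring-fusion question arises at this stage.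

Step 12
Reactants: 16 tert-butyl (2S,3R,4aS)-5-[(5R)-5-tert-butoxyoctyl]-3-[(tert-butyldimethylsilyl)oxy]-2-methyl-3,4,4a,7-tetrahydroquinoline-1(2H)-carboxylate
Product: 17 tert-butyl (2S,3R,4aS,5S,8aR)-5-[(5R)-5-tert-butoxyoctyl]-3-[(tert-butyldimethylsilyl)oxy]-2-methyldecahydroquinoline-1-carboxylate
Conditions: H2 (10 bar), PtO2 (10 mol %), EtOAc, rt
Reagents that add atoms: none
Why: Heterogeneous catalytic hydrogenation should add H2 to the enecarbamate and to the C5=C6 alkene from the face of H4a, the other face being blocked by the pseudoaxial C2 methyl group and by C4; this sets C8a (R, cis ring fusion, H8a cis to H2) and C5 (S, H5 cis to H4a).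

Step 13
Reactants: 17 tert-butyl (2S,3R,4aS,5S,8aR)-5-[(5R)-5-tert-butoxyoctyl]-3-[(tert-butyldimethylsilyl)oxy]-2-methyldecahydroquinoline-1-carboxylate
Product: 18 tert-butyl (2S,3R,4aS,5S,8aR)-5-[(5R)-5-tert-butoxyoctyl]-3-hydroxy-2-methyldecahydroquinoline-1-carboxylate
Conditions: TBAF, THF, rt → 45 °C
Reagents that add atoms: none
Why: Fluoride desilylation frees only the C3 hydroxyl, since the Boc carbamate and the tert-butyl ether are inert to fluoride.

Step 14
Reactants: 19 (2E,4E)-octa-2,4-dienal
Product: 20 (2E,4E)-octa-2,4-dienoic acid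
Conditions: NaClO2, NaH2PO4, 2-methylbut-2-ene, t-BuOH/H2O, 0 °C → rt
Reagents that add atoms: sodium chlorite, [Na+].[O-]Cl=O
Why: Pinnick oxidation converts the dienal into the acid without E/Z isomerisation, 2-methylbut-2-ene trapping the hypochlorous acid.

Step 15
Reactants: 20 (2E,4E)-octa-2,4-dienoic acid; 18 tert-butyl (2S,3R,4aS,5S,8aR)-5-[(5R)-5-tert-butoxyoctyl]-3-hydroxy-2-methyldecahydroquinoline-1-carboxylate
Product: 22 tert-butyl (2S,3R,4aS,5S,8aR)-5-[(5R)-5-tert-butoxyoctyl]-2-methyl-3-{[(2E,4E)-octa-2,4-dienoyl]oxy}decahydroquinoline-1-carboxylate, via mixed anhydride 21 (not isolated)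
Conditions: 20, 2,4,6-trichlorobenzoyl chloride, Et3N, THF, rt; then 18, DMAP, toluene, rt → 40 °C
Reagents that add atoms: 2,4,6-trichlorobenzoyl chloride, O=C(Cl)c1c(Cl)cc(Cl)cc1Cl (carried only in intermediate 21)
Why: Yamaguchi esterification: DMAP attacks the less hindered dienoyl carbonyl of the mixed anhydride and the acylpyridinium acylates the hindered C3 hydroxyl with retention at C3.

Step 16
Reactants: 22 tert-butyl (2S,3R,4aS,5S,8aR)-5-[(5R)-5-tert-butoxyoctyl]-2-methyl-3-{[(2E,4E)-octa-2,4-dienoyl]oxy}decahydroquinoline-1-carboxylate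
Product: 23 lepadin H [(2S,3R,4aS,5S,8aR)-5-[(5R)-5-hydroxyoctyl]-2-methyldecahydroquinolin-3-yl (2E,4E)-octa-2,4-dienoate]
Conditions: TFA/CH2Cl2 (1:1), 0 °C → rt; then aq. NaHCO3/MeOH
Reagents that add atoms: none
Why: Acidolysis (loss of tert-butyl cation) should remove the Boc group and the tert-butyl ether in one operation, the dienoate ester and all stereocentres being stable to acid, and bicarbonate liberates the free amine.

Compound list
1 | (R)-1,2-epoxypentane | CCC[C@@H]1CO1 | starting material
2 | 6-bromohex-1-ene | C=CCCCCBr | starting material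
3 | hex-5-en-1-ylmagnesium bromide | C=CCCCC[Mg]Br | intermediate (not isolated)
4 | (R)-undec-10-en-4-ol | C=CCCCCC[C@H](O)CCC | intermediate
5 | (R)-8-tert-butoxyundec-1-ene | C=CCCCCC[C@H](OC(C)(C)C)CCC | intermediate
6 | 3-[(6R)-6-tert-butoxynonyl]-1,2,4-trioxolane (secondary ozonide, both epimers at the ring carbon) | C1(OCOO1)CCCCC[C@H](OC(C)(C)C)CCC | intermediate (not isolated)
7 | (R)-7-tert-butoxydecanal | O=CCCCCC[C@H](OC(C)(C)C)CCC | intermediate
8 | (R)-7-tert-butoxy-2-methylidenedecanal | C=C(C=O)CCCC[C@H](OC(C)(C)C)CCC | intermediate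
9 | N-Boc-L-alaninal, tert-butyl N-[(2S)-1-oxopropan-2-yl]carbamate | C[C@H](NC(=O)OC(C)(C)C)C=O | starting material
10 | tert-butyl N-[(2S,3R)-3-hydroxyhex-5-en-2-yl]carbamate | C[C@H](NC(=O)OC(C)(C)C)[C@H](O)CC=C | intermediate
11 | tert-butyl N-[(2S,3R)-3-[(tert-butyldimethylsilyl)oxy]hex-5-en-2-yl]carbamate | C[C@H](NC(=O)OC(C)(C)C)[C@H](O[Si](C)(C)C(C)(C)C)CC=C | intermediate
12 | tert-butyl N-[(2S,3R,5E,11R)-11-tert-butoxy-3-[(tert-butyldimethylsilyl)oxy]-6-formyltetradec-5-en-2-yl]carbamate | C[C@H](NC(=O)OC(C)(C)C)[C@H](O[Si](C)(C)C(C)(C)C)C/C=C(/C=O)CCCC[C@H](OC(C)(C)C)CCC | intermediate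
13 | tert-butyl N-[(2S,3R,5E,11R)-11-tert-butoxy-3-[(tert-butyldimethylsilyl)oxy]-6-ethenyltetradec-5-en-2-yl]carbamate | C[C@H](NC(=O)OC(C)(C)C)[C@H](O[Si](C)(C)C(C)(C)C)C/C=C(/C=C)CCCC[C@H](OC(C)(C)C)CCC | intermediate
14 | N-[2-(triisopropylsilyl)ethynyl] derivative of 13 (silyl-capped ynamide) | C[C@H](N(C#C[Si](C(C)C)(C(C)C)C(C)C)C(=O)OC(C)(C)C)[C@H](O[Si](C)(C)C(C)(C)C)C/C=C(/C=C)CCCC[C@H](OC(C)(C)C)CCC | intermediate
15 | N-ethynyl derivative of 13 (terminal ynamide) | C[C@H](N(C#C)C(=O)OC(C)(C)C)[C@H](O[Si](C)(C)C(C)(C)C)C/C=C(/C=C)CCCC[C@H](OC(C)(C)C)CCC | intermediate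
16 | tert-butyl (2S,3R,4aS)-5-[(5R)-5-tert-butoxyoctyl]-3-[(tert-butyldimethylsilyl)oxy]-2-methyl-3,4,4a,7-tetrahydroquinoline-1(2H)-carboxylate | CC(C)(C)[Si](C)(C)O[C@@H]1C[C@H]2C(CCCC[C@H](OC(C)(C)C)CCC)=CCC=C2N(C(=O)OC(C)(C)C)[C@H]1C | intermediate
17 | tert-butyl (2S,3R,4aS,5S,8aR)-5-[(5R)-5-tert-butoxyoctyl]-3-[(tert-butyldimethylsilyl)oxy]-2-methyldecahydroquinoline-1-carboxylate | CC(C)(C)[Si](C)(C)O[C@@H]1C[C@H]2[C@@H](CCCC[C@H](OC(C)(C)C)CCC)CCC[C@H]2N(C(=O)OC(C)(C)C)[C@H]1C | intermediate
18 | tert-butyl (2S,3R,4aS,5S,8aR)-5-[(5R)-5-tert-butoxyoctyl]-3-hydroxy-2-methyldecahydroquinoline-1-carboxylate | O[C@@H]1C[C@H]2[C@@H](CCCC[C@H](OC(C)(C)C)CCC)CCC[C@H]2N(C(=O)OC(C)(C)C)[C@H]1C | intermediate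
19 | (2E,4E)-octa-2,4-dienal | CCC/C=C/C=C/C=O | starting material
20 | (2E,4E)-octa-2,4-dienoic acid | CCC/C=C/C=C/C(=O)O | intermediate
21 | (2E,4E)-octa-2,4-dienoic 2,4,6-trichlorobenzoic anhydride | CCC/C=C/C=C/C(=O)OC(=O)c1c(Cl)cc(Cl)cc1Cl | intermediate (not isolated)
22 | tert-butyl (2S,3R,4aS,5S,8aR)-5-[(5R)-5-tert-butoxyoctyl]-2-methyl-3-{[(2E,4E)-octa-2,4-dienoyl]oxy}decahydroquinoline-1-carboxylate | CCC/C=C/C=C/C(=O)O[C@@H]1C[C@H]2[C@@H](CCCC[C@H](OC(C)(C)C)CCC)CCC[C@H]2N(C(=O)OC(C)(C)C)[C@H]1C | intermediate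
23 | lepadin H, (2S,3R,4aS,5S,8aR)-5-[(5R)-5-hydroxyoctyl]-2-methyldecahydroquinolin-3-yl (2E,4E)-octa-2,4-dienoate | CCC/C=C/C=C/C(=O)O[C@@H]1C[C@H]2[C@@H](CCCC[C@H](O)CCC)CCC[C@H]2N[C@H]1C | target

Total step count: 16. Longest linear sequence: 13 steps (steps 1–4, 7–13, 15, 16).

Steps most likely to fail

Step 11. The terminal ynamide may oligomerise or be hydrated at the metal before oxidative cyclisation, the trisubstituted diene terminus may react sluggishly, and facial discrimination at C4a may be incomplete.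

Step 9. Coupling at the hindered, α-branched carbamate nitrogen may be slow, so that homocoupling of the bromoalkyne consumes the reagent. The fallback builds the alkyne on nitrogen by addition–elimination instead of cross-coupling. It sets out from 13, which with trichloroethene and Cs2CO3 in DMF at 60 °C should give the (E)-1,2-dichloroethenyl carbamate F1. Phenyllithium (2.5 equiv, THF, −78 → −40 °C) then effects elimination and chlorine–lithium exchange to the lithium ynamide, and a methanol quench returns to the route at 15.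

Step 12. The cyclohexa-1,4-diene may aromatise by dehydrogenation on the metal surface, the C5=C6 double bond may migrate before it is reduced (which would scramble C4a), or facial control may be incomplete. The fallback replaces surface hydrogenation by a hydroxyl-directed homogeneous one. It sets out from 16, which is desilylated (TBAF, THF) to the dienamide alcohol F2. Its C3 hydroxyl lies on the H4a face and should direct [Ir(cod)(PCy3)(py)]PF6 (H2, CH2Cl2, rt) to deliver hydrogen to both alkenes from that face, which returns to the route at 18.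

Further compounds
F1 | step 9 | tert-butyl N-[(E)-1,2-dichloroethenyl]-N-[(2S,3R,5E,11R)-11-tert-butoxy-3-[(tert-butyldimethylsilyl)oxy]-6-ethenyltetradec-5-en-2-yl]carbamate | C[C@H](N(/C(Cl)=C\Cl)C(=O)OC(C)(C)C)[C@H](O[Si](C)(C)C(C)(C)C)C/C=C(/C=C)CCCC[C@H](OC(C)(C)C)CCC
F2 | step 12 | tert-butyl (2S,3R,4aS)-5-[(5R)-5-tert-butoxyoctyl]-3-hydroxy-2-methyl-3,4,4a,7-tetrahydroquinoline-1(2H)-carboxylate | O[C@@H]1C[C@H]2C(CCCC[C@H](OC(C)(C)C)CCC)=CCC=C2N(C(=O)OC(C)(C)C)[C@H]1C
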